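**Plan**

1. Ring C (C1' bonded to benzofuran C2, then C2' to C6') carries oxygen on C3' and C5', hydrogen on C4' and prenyl on C2' and C6'. This five-substituent 1,3-dioxygen pattern is what a vinylketene and an oxygenated alkyne deliver, so the retrosynthesis cuts C3'–C4', C5'–C6' and C2'–C3' to give alkenyl diazoketone 17 and silyloxyacetylene 20.
2. Diazoketone 17 is cut at the diazo group (diazo transfer), at its C=C bond (aldol condensation with aldehyde 12) and at the bond from benzofuran C2 to the side-chain CH2 (palladium-catalysed arylation of enol silane 9 by bromide 7).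
3. Bromide 7 is cut at O1–C2 (copper-catalysed closure of dibromoalkene 6) and at the bond from C7 to the quaternary carbon (Claisen rearrangement of prenyl ether 3).
4. Forward: ring A comes from aldehyde 1, the furan ring is closed onto it, the side chain is joined at C2, and ring C is closed last around the carbon already bonded to C2.
5. Late steps are only the removal of the silyl group and of the two methoxymethyl groups.
6. The target has no stereocentre. The only stereo element on the way, the (E)-alkene of 15 to 17, is set by elimination and disappears when ring C becomes aromatic.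

Key step: step 13

Remark: the target is taken as the achiral 2-arylbenzofuran drawn by the SMILES. Abbreviations used in names: Bf = 4,6-bis(methoxymethoxy)-7-(2-methylbut-3-en-2-yl)-1-benzofuran-2-yl; MOM = methoxymethyl; TIPS = triisopropylsilyl.

**Route**

Step 1
Reactants: 1 2,4,6-trihydroxybenzaldehyde; 2 3-methylbut-2-en-1-ol
Product: 3 2,6-dihydroxy-4-[(3-methylbut-2-en-1-yl)oxy]benzaldehyde
Conditions: PPh3, i-PrO2C–N=N–CO2i-Pr, THF, 0 °C to rt
Reagents that add atoms: none
Why: Mitsunobu etherification should take the 4-OH, the most acidic phenol and the only one not hydrogen-bonded to the aldehyde, and it cannot alkylate the ring carbons.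

Step 2
Reactants: 3 2,6-dihydroxy-4-[(3-methylbut-2-en-1-yl)oxy]benzaldehyde
Product: 4 2,4,6-trihydroxy-3-(2-methylbut-3-en-2-yl)benzaldehyde
Conditions: EtOH–H2O (4:1), degassed, 130 °C, sealed tube
Reagents that add atoms: none
Why: Aromatic Claisen rearrangement of the aryl prenyl ether can only end at C3 or C5, which are equivalent by symmetry because the para position carries the aldehyde, and tautomerisation of the dienone gives the ortho 1,1-dimethylallyl group.

Step 3
Reactants: 4 2,4,6-trihydroxy-3-(2-methylbut-3-en-2-yl)benzaldehyde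
Product: 5 2-hydroxy-4,6-bis(methoxymethoxy)-3-(2-methylbut-3-en-2-yl)benzaldehyde
Conditions: MeOCH2Cl (2.2 equiv), i-Pr2NEt, CH2Cl2, 0 °C to rt
Reagents that add atoms: chloromethyl methyl ether, COCCl
Why: Base-mediated O-alkylation to the MOM acetals should take the acidic 4-OH and the unhindered 6-OH, while the 2-OH, chelated to the aldehyde and flanked by the quaternary carbon, stays free, as in the usual selective bis-protection of 1.

Step 4
Reactants: 5 2-hydroxy-4,6-bis(methoxymethoxy)-3-(2-methylbut-3-en-2-yl)benzaldehyde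
Product: 6 2-(2,2-dibromoethenyl)-3,5-bis(methoxymethoxy)-6-(2-methylbut-3-en-2-yl)phenol
Conditions: CBr4, PPh3, Et3N, CH2Cl2, 0 °C
Reagents that add atoms: carbon tetrabromide, BrC(Br)(Br)Br
Why: Ramirez dibromo-olefination (Wittig reaction of Ph3P=CBr2) converts the aldehyde, and Et3N takes up HBr so that the MOM acetals and the free phenol survive.

Step 5
Reactants: 6 2-(2,2-dibromoethenyl)-3,5-bis(methoxymethoxy)-6-(2-methylbut-3-en-2-yl)phenol
Product: 7 2-bromo-4,6-bis(methoxymethoxy)-7-(2-methylbut-3-en-2-yl)-1-benzofuran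
Conditions: CuI (5 mol %), K3PO4, THF, 80 °C
Reagents that add atoms: none
Why: Copper-catalysed intramolecular Ullmann-type O-vinylation of the gem-dibromoalkene closes the furan ring and leaves the second bromine at C2, so the position of the halogen is fixed by construction.

Step 6
Reactants: 8 6-methylhept-5-en-2-one
Product: 9 trimethyl[(6-methylhepta-1,5-dien-2-yl)oxy]silane
Conditions: LiN(i-Pr)2, THF, −78 °C; Me3SiCl
Reagents that add atoms: chlorotrimethylsilane, C[Si](C)(C)Cl
Why: Kinetic deprotonation of the methyl ketone at the methyl group and O-silylation give the terminal silyl enol ether, which fixes the site of the coming arylation.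

Step 7
Reactants: 7 2-bromo-4,6-bis(methoxymethoxy)-7-(2-methylbut-3-en-2-yl)-1-benzofuran; 9 trimethyl[(6-methylhepta-1,5-dien-2-yl)oxy]silane
Product: 10 1-Bf-6-methylhept-5-en-2-one
Conditions: Pd2(dba)3 (2.5 mol %), P(t-Bu)3, Bu3SnF, CsF, PhMe, 85 °C
Reagents that add atoms: none
Why: Palladium-catalysed α-arylation of a silyl enol ether through its tin enolate (fluoride activation, Bu3SnF returned by CsF) joins benzofuran C2 to the former methyl carbon only, since the enolate geometry is preset in 9.

Step 8
Reactants: 11 4-methylpent-3-en-1-ol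
Product: 12 4-methylpent-3-enal
Conditions: Dess–Martin periodinane, NaHCO3, CH2Cl2, 0 °C; used at once as a solution
Reagents that add atoms: none
Why: Buffered Dess–Martin oxidation is neutral and fast, so the β,γ-double bond should not move into conjugation before the aldehyde is used.

Step 9
Reactants: 10 1-Bf-6-methylhept-5-en-2-one; 12 4-methylpent-3-enal
Product: 13 7-Bf-8-hydroxy-2,11-dimethyldodeca-2,10-dien-6-one (mixture of diastereomers)
Conditions: LiN(SiMe3)2, THF, −78 °C; 12; AcOH quench at −78 °C
Reagents that add atoms: none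
Why: Aldol addition of the lithium enolate formed at the benzofuranyl CH2, by far the more acidic α position, to the aldehyde at low temperature; the two new stereocentres are removed in the next step.

Step 10
Reactants: 13 7-Bf-8-hydroxy-2,11-dimethyldodeca-2,10-dien-6-one
Product: 15 (7E)-7-Bf-2,11-dimethyldodeca-2,7,10-trien-6-one, via mesylate 14 (not isolated)
Conditions: MeSO2Cl, Et3N, CH2Cl2, −20 °C; DBU, 0 °C
Reagents that add atoms: none
Why: Mesylation and E1cB elimination through the acidic α-hydrogen should give the more stable (E)-enone, with the chain CH2 trans to the acyl group, under conditions too mild to deprotonate the doubly allylic CH2.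

Step 11
Reactants: 15 (7E)-7-Bf-2,11-dimethyldodeca-2,7,10-trien-6-one
Product: 17 (7E)-7-Bf-5-diazo-2,11-dimethyldodeca-2,7,10-trien-6-one, via trifluoroacetyl diketone 16 (not isolated)
Conditions: LiN(SiMe3)2, THF, −78 °C; CF3CO2CH2CF3; then MeSO2N3, Et3N, H2O (1 equiv), MeCN, rt
Reagents that add atoms: methanesulfonyl azide, CS(=O)(=O)N=[N+]=[N-]
Why: Detrifluoroacetylative diazo transfer: the kinetic enolate forms at the α' CH2 (the doubly allylic CH2 lies anti to the carbonyl and out of reach of the coordinated amide), Claisen acylation activates that carbon, and the sulfonyl azide delivers N2 with loss of the trifluoroacetyl group.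

Step 12
Reactants: 18 ethyl dibromoacetate
Product: 20 (ethynyloxy)tri(propan-2-yl)silane, via lithium ethynolate 19 (not isolated)
Conditions: t-BuLi (4 equiv), THF, −78 to 0 °C; i-Pr3SiCl (2.2 equiv), −78 °C to rt
Reagents that add atoms: chlorotri(propan-2-yl)silane, CC(C)[Si](Cl)(C(C)C)C(C)C
Why: Two bromine–lithium exchanges give an ester dianion that expels ethoxide to the lithium ynolate (ester dianion cleavage), and the bulky silyl chloride silylates it on oxygen.

Step 13
Reactants: 17 (7E)-7-Bf-5-diazo-2,11-dimethyldodeca-2,7,10-trien-6-one; 20 (ethynyloxy)tri(propan-2-yl)silane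
Product: 24 3-Bf-2,4-bis(3-methylbut-2-en-1-yl)-5-[(triisopropylsilyl)oxy]phenol, via vinylketene 21 (not isolated), via cyclobutenone 22 (not isolated), via dienylketene 23 (not isolated)
Conditions: hν (300 nm, Pyrex), 20 (3 equiv), degassed ClCH2CH2Cl, rt; then 80 °C
Reagents that add atoms: none
Why: Irradiation expels N2 from 17 with 1,2-shift of the alkenyl group (photochemical Wolff rearrangement), giving vinylketene 21 whose carbonyl carbon is the future C3' and whose α carbon is C6'. The ynol ether then adds in a (2+2) sense, its nucleophilic CH terminus (C4') bonding to the ketene carbonyl carbon and its oxygen-bearing carbon (C5') to C6', and at 80 °C the resulting 4-alkenylcyclobutenone 22 opens in a four-electron electrocyclic step to dienylketene 23. Ring C closes by thermal six-electron electrocyclisation that joins C3' to C2', and enolisation gives the phenol; this is the diazoketone variant of the Danheiser benzannulation, for which silyloxyalkynes are established partners that give resorcinol monosilyl ethers. No stereocentre is formed. The step needs regiocontrol in the (2+2) addition, which the polarisation of the ynol ether against the electrophilic ketene carbon supplies, so that oxygen ends on C5' and hydrogen on C4'. It also needs alkenyl migration to outrun the 1,2-hydrogen shift from the allylic CH2 on the diazo carbon, for which direct unsensitised irradiation is chosen, and the (E) geometry of 17 places hydrogen, not the prenyl chain, on the inside of the closing triene.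

Step 14
Reactants: 24 3-Bf-2,4-bis(3-methylbut-2-en-1-yl)-5-[(triisopropylsilyl)oxy]phenol
Product: 25 5-Bf-4,6-bis(3-methylbut-2-en-1-yl)benzene-1,3-diol
Conditions: Bu4NF, AcOH, THF, 0 °C
Reagents that add atoms: none
Why: Fluoride-induced cleavage of the aryl silyl ether, buffered with acetic acid so that the electron-rich resorcinol is never held as a phenoxide, leaves the MOM acetals untouched.

Step 15
Reactants: 25 5-Bf-4,6-bis(3-methylbut-2-en-1-yl)benzene-1,3-diol
Product: 26 5-[4,6-dihydroxy-7-(2-methylbut-3-en-2-yl)-1-benzofuran-2-yl]-4,6-bis(3-methylbut-2-en-1-yl)benzene-1,3-diol (CNP0115465.0)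
Conditions: 3 M aq HCl, MeOH, 25 to 40 °C, stopped at full conversion
Reagents that add atoms: none
Why: Acid-catalysed acetal exchange with methanol removes both MOM groups, and dilute acid at low temperature is used so that the prenyl groups ortho to free phenols are not protonated and closed to chromans.

**Compound list**

1 | 2,4,6-trihydroxybenzaldehyde | O=Cc1c(O)cc(O)cc1O | starting material
2 | 3-methylbut-2-en-1-ol | CC(C)=CCO | starting material
3 | 2,6-dihydroxy-4-[(3-methylbut-2-en-1-yl)oxy]benzaldehyde | O=Cc1c(O)cc(OCC=C(C)C)cc1O | intermediate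
4 | 2,4,6-trihydroxy-3-(2-methylbut-3-en-2-yl)benzaldehyde | O=Cc1c(O)cc(O)c(C(C)(C)C=C)c1O | intermediate
5 | 2-hydroxy-4,6-bis(methoxymethoxy)-3-(2-methylbut-3-en-2-yl)benzaldehyde | O=Cc1c(OCOC)cc(OCOC)c(C(C)(C)C=C)c1O | intermediate
6 | 2-(2,2-dibromoethenyl)-3,5-bis(methoxymethoxy)-6-(2-methylbut-3-en-2-yl)phenol | BrC(Br)=Cc1c(OCOC)cc(OCOC)c(C(C)(C)C=C)c1O | intermediate
7 | 2-bromo-4,6-bis(methoxymethoxy)-7-(2-methylbut-3-en-2-yl)-1-benzofuran | Brc1cc2c(OCOC)cc(OCOC)c(C(C)(C)C=C)c2o1 | intermediate
8 | 6-methylhept-5-en-2-one | CC(=O)CCC=C(C)C | starting material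
9 | trimethyl[(6-methylhepta-1,5-dien-2-yl)oxy]silane | C=C(O[Si](C)(C)C)CCC=C(C)C | intermediate
10 | 1-Bf-6-methylhept-5-en-2-one | CC(C)=CCCC(=O)Cc1cc2c(OCOC)cc(OCOC)c(C(C)(C)C=C)c2o1 | intermediate
11 | 4-methylpent-3-en-1-ol | CC(C)=CCCO | starting material
12 | 4-methylpent-3-enal | CC(C)=CCC=O | intermediate
13 | 7-Bf-8-hydroxy-2,11-dimethyldodeca-2,10-dien-6-one (diastereomer mixture, racemic) | CC(C)=CCCC(=O)C(C(O)CC=C(C)C)c1cc2c(OCOC)cc(OCOC)c(C(C)(C)C=C)c2o1 | intermediate
14 | 7-Bf-2,11-dimethyl-6-oxododeca-2,10-dien-8-yl methanesulfonate (not isolated) | CC(C)=CCCC(=O)C(C(OS(C)(=O)=O)CC=C(C)C)c1cc2c(OCOC)cc(OCOC)c(C(C)(C)C=C)c2o1 | intermediate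
15 | (7E)-7-Bf-2,11-dimethyldodeca-2,7,10-trien-6-one | CC(C)=CC/C=C(/C(=O)CCC=C(C)C)c1cc2c(OCOC)cc(OCOC)c(C(C)(C)C=C)c2o1 | intermediate
16 | (7E)-7-Bf-2,11-dimethyl-5-(trifluoroacetyl)dodeca-2,7,10-trien-6-one (not isolated) | CC(C)=CC/C=C(/C(=O)C(CC=C(C)C)C(=O)C(F)(F)F)c1cc2c(OCOC)cc(OCOC)c(C(C)(C)C=C)c2o1 | intermediate
17 | (7E)-7-Bf-5-diazo-2,11-dimethyldodeca-2,7,10-trien-6-one | CC(C)=CC/C=C(/C(=O)C(=[N+]=[N-])CC=C(C)C)c1cc2c(OCOC)cc(OCOC)c(C(C)(C)C=C)c2o1 | intermediate
18 | ethyl dibromoacetate | CCOC(=O)C(Br)Br | starting material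
19 | lithium ethynolate (not isolated) | [Li+].[O-]C#C | intermediate
20 | (ethynyloxy)tri(propan-2-yl)silane | C#CO[Si](C(C)C)(C(C)C)C(C)C | intermediate
21 | 3-Bf-7-methyl-2-(3-methylbut-2-en-1-yl)octa-1,3,6-trien-1-one, chain CH2 trans to C2 (vinylketene, not isolated) | O=C=C(CC=C(C)C)/C(=C/CC=C(C)C)c1cc2c(OCOC)cc(OCOC)c(C(C)(C)C=C)c2o1 | intermediate
22 | 4-(1-Bf-5-methylhexa-1,4-dien-1-yl)-4-(3-methylbut-2-en-1-yl)-3-[(triisopropylsilyl)oxy]cyclobut-2-en-1-one (racemic, not isolated) | O=C1C=C(O[Si](C(C)C)(C(C)C)C(C)C)C1(CC=C(C)C)/C(=C/CC=C(C)C)c1cc2c(OCOC)cc(OCOC)c(C(C)(C)C=C)c2o1 | intermediate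
23 | 5-Bf-9-methyl-4-(3-methylbut-2-en-1-yl)-3-[(triisopropylsilyl)oxy]deca-1,3,5,8-tetraen-1-one (dienylketene, not isolated) | O=C=C/C(O[Si](C(C)C)(C(C)C)C(C)C)=C(CC=C(C)C)\C(=C\CC=C(C)C)c1cc2c(OCOC)cc(OCOC)c(C(C)(C)C=C)c2o1 | intermediate
24 | 3-Bf-2,4-bis(3-methylbut-2-en-1-yl)-5-[(triisopropylsilyl)oxy]phenol | C=CC(C)(C)c1c(OCOC)cc(OCOC)c2cc(-c3c(CC=C(C)C)c(O)cc(O[Si](C(C)C)(C(C)C)C(C)C)c3CC=C(C)C)oc12 | intermediate
25 | 5-Bf-4,6-bis(3-methylbut-2-en-1-yl)benzene-1,3-diol | C=CC(C)(C)c1c(OCOC)cc(OCOC)c2cc(-c3c(CC=C(C)C)c(O)cc(O)c3CC=C(C)C)oc12 | intermediate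
26 | 5-[4,6-dihydroxy-7-(2-methylbut-3-en-2-yl)-1-benzofuran-2-yl]-4,6-bis(3-methylbut-2-en-1-yl)benzene-1,3-diol | C=CC(C)(C)c1c(O)cc(O)c2cc(-c3c(CC=C(C)C)c(O)cc(O)c3CC=C(C)C)oc12 | target

**Count and risks**

Total steps: 15. Longest linear sequence: 12 steps (1, 2, 3, 4, 5, 7, 9, 10, 11, 13, 14, 15).

Steps most likely to fail:

Step 13. After loss of N2, a 1,2-hydrogen shift from the allylic CH2 on the diazo carbon may outrun the alkenyl migration, and the benzofuranyl enone chromophore may undergo secondary photochemistry. The fallback makes the same vinylketene thermally, without a carbene, from a cyclobutenone, and sets out from bromide 7. Lithium ethoxyacetylide (from ethoxyacetylene and n-BuLi) would be alkylated with prenyl bromide to 1-ethoxy-5-methylhex-4-en-1-yne F1. 5-Methylhex-4-enoic acid and oxalyl chloride would give 5-methylhex-4-enoyl chloride F2, whose ketene (Et3N) should add in a (2+2) sense to F1 to give 3-ethoxy-2,4-bis(3-methylbut-2-en-1-yl)cyclobut-2-en-1-one F3. Bromide 7 would be converted to the 2-lithiobenzofuran (t-BuLi, THF, −78 °C) and added to the carbonyl group of F3; dilute acid on work-up, with allylic transposition, should give 3-Bf-2,4-bis(3-methylbut-2-en-1-yl)cyclobut-2-en-1-one F4. Heating F4 with 20 at 80 to 110 °C opens the four-membered ring to vinylketene 21, where the route is rejoined and runs on to 24.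

Step 9. The β,γ-double bond of 12 may move into conjugation under the basic conditions, and the aldolate may revert by retro-aldol cleavage before it is quenched. The fallback brings in the chain by alkylation and makes the alkene by dehydrogenation, setting out from ketone 10. Its sodium enolate (NaH, THF–DMF, 0 °C) would be alkylated with commercial 5-bromo-2-methylpent-2-ene to 7-Bf-2,11-dimethyldodeca-2,10-dien-6-one F5. Thermodynamic silylation (Me3SiCl, NaI, Et3N, MeCN) should give the aryl-conjugated silyl enol ether 7-Bf-2,11-dimethyl-6-[(trimethylsilyl)oxy]dodeca-2,6,10-triene F6. Saegusa–Ito oxidation with Pd(OAc)2 in MeCN, in which β-hydride elimination can only run toward the chain, returns to the route at enone 15.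

Step 3. Discrimination between the two aldehyde-chelated phenols (O2 against O6) may be poor, or alkylation may run on, which would leave the wrong phenol for the furan closure. The fallback tells the two oxygens apart before the rearrangement and sets out from ether 3. One equivalent of MeOCH2Cl with i-Pr2NEt should cap one of the two equivalent chelated phenols and give 2-hydroxy-6-(methoxymethoxy)-4-[(3-methylbut-2-en-1-yl)oxy]benzaldehyde F7. Claisen rearrangement under the conditions of step 2 is then expected to go to C3, next to the remaining chelated phenol (bond fixation by the hydrogen-bonded ring, and C5 shielded by the MOM group), to give 2,4-dihydroxy-6-(methoxymethoxy)-3-(2-methylbut-3-en-2-yl)benzaldehyde F8. MOM protection of its only non-chelated phenol (O4) returns to the route at 5.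

**Further compounds**

F1 | step 13 | 1-ethoxy-5-methylhex-4-en-1-yne | CCOC#CCC=C(C)C
F2 | step 13 | 5-methylhex-4-enoyl chloride | CC(C)=CCCC(Cl)=O
F3 | step 13 | 3-ethoxy-2,4-bis(3-methylbut-2-en-1-yl)cyclobut-2-en-1-one | CCOC1=C(CC=C(C)C)C(=O)C1CC=C(C)C
F4 | step 13 | 3-Bf-2,4-bis(3-methylbut-2-en-1-yl)cyclobut-2-en-1-one | CC(C)=CCC1C(=O)C(CC=C(C)C)=C1c1cc2c(OCOC)cc(OCOC)c(C(C)(C)C=C)c2o1
F5 | step 9 | 7-Bf-2,11-dimethyldodeca-2,10-dien-6-one | CC(C)=CCCC(=O)C(CCC=C(C)C)c1cc2c(OCOC)cc(OCOC)c(C(C)(C)C=C)c2o1
F6 | step 9 | 7-Bf-2,11-dimethyl-6-[(trimethylsilyl)oxy]dodeca-2,6,10-triene | CC(C)=CCCC(O[Si](C)(C)C)=C(CCC=C(C)C)c1cc2c(OCOC)cc(OCOC)c(C(C)(C)C=C)c2o1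
F7 | step 3 | 2-hydroxy-6-(methoxymethoxy)-4-[(3-methylbut-2-en-1-yl)oxy]benzaldehyde | O=Cc1c(O)cc(OCC=C(C)C)cc1OCOC
F8 | step 3 | 2,4-dihydroxy-6-(methoxymethoxy)-3-(2-methylbut-3-en-2-yl)benzaldehyde | O=Cc1c(OCOC)cc(O)c(C(C)(C)C=C)c1O
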